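The constants are invented, and the outcome is calculated.

A closed, stirred vessel holds a starting complex that is to exchange a ligand twice, and it leaks material sideways on the way.

    starting complex + incoming ligand → leaving ligand + complex with one exchanged (k1 = 5.9 M⁻¹ s⁻¹)
    complex with one exchanged + incoming ligand → leaving ligand + complex with two exchanged (k2 = 0.20 M⁻¹ s⁻¹)
    complex with one exchanged → side product (k3 = 0.58 s⁻¹)
    starting complex ⇌ dormant form (K4 = 2.4, k4 = 0.0084 s⁻¹)
    protic impurity + starting complex → quenched substrate (k5 = 2.3 M⁻¹ s⁻¹)

| flask | starting complex | incoming ligand | protic impurity | time |
|---|---|---|---|---|
| teal | 0.030 M | 0.100 M | 0.0300 M | 2.5 min |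
| grey | 0.040 M | 0.100 M | 0.0300 M | 2.5 min |
| violet | 0.060 M | 0.100 M | 0.0300 M | 2.5 min |
| amber | 0.10 M | 0.100 M | 0.0300 M | 2.5 min |
| red | 0.15 M | 0.100 M | 0.0300 M | 2.5 min |

- [complex with two exchanged] at the end for teal, grey, violet, amber, red, in this order
- the course of these numbers from the first flask to the last (falls all the way / hardly changes / falls, then rises / rises, then falls / rises all the way)

- "hardly changes" means that all values lie within two and a half points (for a concentration: within two and a half percent of the largest)
- run time (teal): 2.5 min

Follow one molecule of starting complex and ask for its chance at each fork. Treat each way as a first-order rate at the charged concentrations, so that the chance of a way is its rate over the sum of the rates.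

| fork | way on | way off | chance of going on |
|---|---|---|---|
| starting complex | 0.590 s⁻¹ | 0.0690 s⁻¹ | 89.5% |
| complex with one exchanged | 0.0200 s⁻¹ | 0.58 s⁻¹ | 3.33% |

Read the first row: at the charged concentrations the exchange is faster than quenching, and the forward passage to the dormant form, at 0.0084 s⁻¹, is far slower than the exchange, so leave it out of this reckoning.

Read the second row and call its last entry the onward chance: the fraction of complex with one exchanged that takes a second ligand instead of becoming side product, a selectivity that moves with the ligand present at that moment. At the charged ligand, nearly all of this complex becomes side product. The way off is far faster than the way on, so the onward chance follows the ligand almost in proportion.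

Each molecule passing the first fork takes one ligand, so use the mean of the ligand's start and end. In teal the mean is 86.6% of the ligand charge, and the two chances together give 2.60% of the complex charge, or 7.79 × 10⁻⁴ M. In amber the mean is 55.2%, giving 1.67%, or 0.00167 M, which is more than teal.

Red asks for 1.34 ligand charges, so my mean fails there and my reckoning gives no number. Red's time constant for the ligand by step 1 at the start, 1.13 s, is shorter than the 1.72 s of the complex with one exchanged by step 3, whereas teal's 5.65 s is longer. So I commit to a row that rises to amber and then falls.

The forecast gives 7.200 × 10⁻⁴ M, 8.700 × 10⁻⁴ M, 0.00102 M, 0.001 M and 8.000 × 10⁻⁴ M, and rises, then falls, its ground being that more starting complex “uses up the ligand before the intermediate builds”, the intermediate being the complex with one exchanged. My teal and amber figures both stand higher than the forecast's, and its highest point is violet, where I put mine at amber.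

The flasks give 7.08 × 10⁻⁴ M, 8.67 × 10⁻⁴ M, 0.00108 M, 0.00116 M and 9.24 × 10⁻⁴ M, and the course rises, then falls, with the turn at 0.087 M of starting complex. Red's incoming ligand stands at 0% of its charge after 2.50 min, with 5.14% of the complex charge still standing as starting complex. Now take grey, whose incoming ligand ends at 64% of its charge: at the mean of the ligand's charge and end the onward chance is 2.75%, and with the first fork that makes 2.46% of the complex charge, where the grey flask holds 2.17% as complex with two exchanged.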